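Readings and results were computed for substances that don't exist, noise included.

The analyst of Wednesday's and Tuesday's runs has Q and G at each sampling, and no reading of X or E.

| flask | Q | X | E | remark | time |
|---|---|---|---|---|---|
| Wednesday's | 1 M | 0.76 M | 0.30 M | run made earlier |  |
| Tuesday's | 1 M | 0.81 M | 0.30 M | run made earlier |  |
| alder | 1.0 M | 0.900 M | 0.300 M |  | 6.0 h |
| larch | 1.0 M | 1.20 M | 0.300 M |  | 6.0 h |

- Wednesday's (time / h: Q / %, G / %): 0.333: 54, 15; 0.833: 43, 28; 2.00: 38, 33; 4.00: 34, 32
- Tuesday's (time / h: Q / %, G / %): 0.500: 48, 24; 1.33: 39, 30; 2.50: 36, 33; 4.00: 34, 33

(scatter of a reading: 1.5 percentage points)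



- part of the Q that has reacted at the end, alder
- part of the Q that has reacted at the end, larch
- what raising the concentration of X from its lowest to its highest value here does to the part of the Q that has reacted (changes below 5 percentage points count as none) (no change / it rises / it falls)

Two columns can be built from these readings, in fractions of the Q charged. The lost share is the Q gone but not found as G. The stall quotient (an apparent equilibrium constant) is G divided by Q and by the X excess, which is X charged minus G and so assumes one X per G.

| Reading | Lost share | Quotient |
|---|---|---|
| Wednesday's, 0.333 h | 31.0% | 0.455 |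
| Wednesday's, 2.00 h | 29.0% | 2.02 |
| Wednesday's, 4.00 h | 34.0% | 2.14 |
| Tuesday's, 4.00 h | 33.0% | 2.02 |

The lost share barely moves from the first row on, given the 2.1 percentage points of scatter in a difference of two readings, and it lies near E's share of the charge, 30.0%. The readings show this only up to 4.00 h, but this reckoning takes the share as frozen there, and so estimates the reacted part as that share plus G. The quotient climbs and then stands, and the last two rows agree across two runs, though their X charges lie close together. Tuesday's last reading gives the frozen value, the stall quotient 2.02.

Solving the quotient with Q as the unlost remainder minus G gives G of 36.4% in alder, so 66.4% reacted. In larch G is 42.7%, so 72.7% reacted.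

The forecast says 69% and 76%, and it rises, on the ground that “the stall isn't simple exhaustion”. This reckoning lies lower in both flasks .

Alder gives 67.1% and larch 75.9%, so with X raised from alder's charge to larch's, it rises, by 8.8 points. Alder's free X stands at 23.7% of its charge, less than the 58.8% the quotient counts, and L holds 0.294 M. The quotient is thus a bookkeeping figure: with all the reacted Q above E's share counted as G, the results give 2.13 in alder and 2.56 in larch.

    Q + X ⇌ Z + G (K = 0.380, k = 3.50 × 10⁻⁴ /M/s)
    X + Z ⇌ L, settled at all times (K = 18.0 /M)
    Q + E → D (k = 0.00270 /M/s)
    X + G → J (k = 1.20 × 10⁻⁵ /M/s)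

Larch with X cut to 0.48 M keeps the same E share, and the frozen quotient gives G of 23.3%, so 53.3% reacted. That flask gives 52.8%, with G at 22.1%.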